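Wednesday's and Saturday's runs differ in c(racemization catalyst), 27 mM against 60 mM, yet at 80.0 s their left-handed product reads 37.3% and 37.9%, a gap of 0.6 percentage points against a scatter of 0.3 points per reading. Cedar and maple, at 40 mM, lie between the two in that charge, so I pool these two runs.

in all of them: left-handed substrate 0.80 M; right-handed substrate 0.80 M

|  | partner | free catalyst | racemization catalyst | added ligand | remark | time |
|---|---|---|---|---|---|---|
| Wednesday's | 1.6 M | 7 mM | 27 mM | 4.8 mM | run made earlier |  |
| Saturday's | 1.6 M | 7 mM | 60 mM | 4.8 mM | run made earlier |  |
| Sunday's | 1.6 M | 7 mM | 40 mM | 7.2 mM | run made earlier |  |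
| cedar | 1.60 M | 7.0 mM | 40 mM | 4.8 mM |  | 2.0 min |
| maple | 1.60 M | 7.0 mM | 40 mM | 4.8 mM |  | 6.0 min |

- Wednesday's (time / s: left-handed product / %, right-handed product / %): 10.0: 17.3, 6.2; 20.0: 23.9, 9.6; 30.0: 27.9, 11.8; 40.0: 31.1, 14.0; 50.0: 32.7, 15.2; 60.0: 35.3, 16.1; 80.0: 37.3, 18.5
- Saturday's (time / s: left-handed product / %, right-handed product / %): 10.0: 17.3, 6.3; 12.0: 18.8, 6.7; 20.0: 23.4, 9.2; 30.0: 28.0, 11.9; 40.0: 30.7, 13.6; 60.0: 35.0, 15.6; 80.0: 37.9, 18.4
- Sunday's (time / s: left-handed product / %, right-handed product / %): 10.0: 15.1, 5.7; 20.0: 20.8, 8.4; 40.0: 26.8, 11.4; 80.0: 33.4, 14.9

(each reading ± 0.3 percentage points)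

- free catalyst is single-handed; left-handed substrate and right-handed substrate are mirror images of each other, charged as a racemate, each of them at the stated concentration
- steps thought possible: partner + free catalyst + left-handed substrate -> free catalyst + left-handed product; left-handed product <-> right-handed product; 2 partner -> homo dimer; left-handed substrate + racemization catalyst <-> right-handed substrate + racemization catalyst; free catalyst + added ligand <-> idle complex; partner + free catalyst + right-handed substrate -> free catalyst + right-handed product
- an excess is the difference of the two amounts in percent of their sum
- an excess is below zero if the other one leads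

* the winner by excess of left-handed product over right-handed product in the product; "neither" if no more than 2 percentage points parts them (cedar / maple / neither)
* excess of left-handed product over right-handed product in the product at the end, cedar
* excess of left-handed product over right-handed product in the product at the end, maple

The decision is when to stop: at cedar's time or at maple's. You need two things for it.

The first is λ, minus the logarithm of the fraction of one substrate not yet turned into its product, each substrate being half of the charge. The ratio of λ for left to λ for right is the selectivity factor. At the last readings it reads 2.97 on Wednesday, 3.09 on Saturday and 3.12 on Sunday, although Sunday's run, charged with 7.2 mM of added ligand, stood lower there, at 33.4% of left-handed product. I carry their mean, 3.06.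

The second is how λ grows. Pooled, left λ is 0.641 at 20.0 s, 0.962 at 40.0 s and 1.39 at 80.0 s. I replace the curve beyond by one mean step per doubling of time, the latest, 0.432. Then I check the error with the step before it, 0.322.

| flask | step | left λ | left into product | right into product | excess |
|---|---|---|---|---|---|
| cedar | latest | 1.65 | 80.7% | 41.7% | 31.9% |
| maple | latest | 2.33 | 90.3% | 53.4% | 25.7% |
| cedar | earlier | 1.58 | 79.5% | 40.4% | 32.6% |
| maple | earlier | 2.09 | 87.7% | 49.6% | 27.8% |

Cedar leads by 6.2 points, and with the earlier step by 4.8 points, still more than the margin of 2 points. So I would stop at cedar's time. Waiting for maple's raises the reckoned product from 61.2% to 71.8% of the charge, and it costs those points of excess.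

The forecast names cedar, with 31% and 25%, holding that “the product excess falls with conversion”.

The flask gives 32.4% for cedar and 25.7% for maple, so cedar leads.

    partner + free catalyst + left-handed substrate → free catalyst + left-handed product (k = 5.90 M⁻² s⁻¹)
    left-handed product ⇌ right-handed product (k = 3.80 × 10⁻⁴ s⁻¹)
    2 partner → homo dimer (k = 0.00320 M⁻¹ s⁻¹)
    left-handed substrate + racemization catalyst ⇌ right-handed substrate + racemization catalyst, rate k4*[racemization catalyst]*[left-handed substrate] forward; the back reaction follows from the equilibrium constant (k = 0.0510 M⁻¹ s⁻¹)
    free catalyst + added ligand ⇌ idle complex (K = 860 M⁻¹, k = 18.0 M⁻¹ s⁻¹)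
    partner + free catalyst + right-handed substrate → free catalyst + right-handed product (k = 1.90 M⁻² s⁻¹)

A neighbour of cedar is charged with 0.64 M of partner, its other charges and its time held. It ends with left-handed product at 22.8% of the two substrates charged together, so its left λ is 0.608. Dividing by the selectivity factor 3.06 gives 18.0% of the right-handed charge turned into its product, and with 45.6% of the left-handed charge, an excess of 43.3%. The neighbour itself stands at 41.8%, with 12% of its partner left.

The readings stem from a simulated flask from invented constants.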